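(All runs were generated by integration with constants of no real substance, noise included.)

The north flask and the north-west flask differed in one setting, the reagent charge, 1.8 equiv against 1.2 equiv, and I wanted from them the apparent order in reagent in the north flask, with substrate as the limiting reagent in both.

the same everywhere: substrate 0.20 M; free catalyst 1.2 mol%

| charge | reagent | remark |
|---|---|---|
| north | 1.8 equiv | the very flask that is asked about, followed so far |
| north-west | 1.2 equiv | run made earlier |
| flask | 1.80 equiv |  |

| run | time / min | product / % | substrate / % |
|---|---|---|---|
| north | 0.167 | 0.5 | 98.1 |
| north | 0.333 | 0.5 | 98.1 |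
| north | 0.667 | 2.8 | 98.1 |
| north | 1.00 | 3.7 | 94.9 |
| north | 1.33 | 3.5 | 95.8 |
| north | 2.00 | 5.3 | 93.3 |
| north | 2.50 | 6.7 | 91.2 |
| north-west | 0.333 | 1.6 | 99.4 |
| north-west | 0.500 | 1.1 | 98.6 |
| north-west | 0.833 | 1.7 | 98.3 |
| north-west | 1.33 | 5.0 | 95.7 |
| north-west | 2.00 | 4.6 | 93.3 |
| north-west | 3.00 | 11.0 | 91.3 |
| north-west | 4.00 | 11.8 | 89.4 |

(standard deviation of a reading: 1 percentage point)



1. apparent order in reagent when 10% of the substrate are converted (percent change of the rate of making product for one percent more reagent charged)

I folded scatter, conversion and charge ratio into one number, the order width 0.349: the error of an order taken from one pair of rates, which is the scatter of 1 percentage point on a signal of 10%, times the root of two for two rates, over the logarithm of the charge ratio. An order of one and an order of zero thus stand 2.87 widths apart, so the runs could tell which side of one half the flask lies on. From the last readings, substrate loss gave 0.700 and product gave −0.237. Their mean, 0.232, carries 0.247, and even with that added it stayed below one half, so I committed to an order under one half. One number was not quite enough, though: the two estimates lay 0.937 apart, more than one width.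

The forecast gave 0.1, holding that “50% more reagent barely changes the rate”.

The simulation gave 0.085.

    substrate + free catalyst → catalyst intermediate A (k = 150 /M/min)
    catalyst intermediate A → catalyst intermediate B (k = 5.90 /min)
    reagent + catalyst intermediate B → catalyst intermediate C (k = 110 /M/min)
    catalyst intermediate C ⇌ catalyst intermediate D (K = 0.610, k = 48.0 /min)
    catalyst intermediate D → free catalyst + product (k = 34.0 /min)
    catalyst intermediate A → spent catalyst (k = 0.180 /min)

At 3.00 min the flask held 38.5% of its catalyst as catalyst intermediate A, the resting state, more than any other form, against 6.06% as catalyst intermediate B, the form that meets the reagent. Measured in the order width of 0.349, the order of 0.085 comes to 0.244 of a width, and for a signal of 16.4%, the product in the flask at 6.00 min, the width comes to 0.213.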